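## Retrosynthetic overview

1. Target ⇐ hydrogenolysis of the fully O‑protected oxolane; oxolane ⇐ 5‑exo Williamson closure of a 1,4‑diol (benzylic oxygen attacks a primary tosylate, so the benzylic C–O bond is never broken) ⇐ LiAlH4 opening of a γ‑lactone.
2. Quaternary carbinol ⇐ alkylation of the α‑alkoxy γ‑lactone enolate with 3,4‑dimethoxybenzyl bromide, anti to the two cis substituents (CH2OBn and aryl).
3. Lactone ⇐ γ‑hydroxy α‑alkoxy acid ⇐ aldehyde + CH2=CHMgBr, O‑protection, oxidative cleavage, Pinnick oxidation.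
4. Key C–C bond (aryl carbinol carbon to its neighbour, two contiguous stereocentres): Evans syn‑aldol of the N‑[3‑(benzyloxy)propanoyl] derivative of (R)‑4‑benzyloxazolidinone with 3,4‑bis(benzyloxy)benzaldehyde.
5. Ring order: γ‑lactone first (temporary template for the quaternary centre), reductively opened, then the oxolane ring last.

Assumption: target locants follow the oxolane ring (O1, C2 = ring CH2, C3 = C(OH)(benzyl), C4 = CH–CH2OH, C5 = CH–aryl), and the given SMILES is read as (3R,4R,5R), with aryl, CH2OH and OH all on one face.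

## Route

Step 1
Reactants: 1 (R)-4-benzyl-1,3-oxazolidin-2-one; 2 3-(benzyloxy)propanoic acid
Product: 4 (4R)-4-benzyl-3-[3-(benzyloxy)propanoyl]-1,3-oxazolidin-2-one, via mixed pivalic anhydride 3 (not isolated)
Conditions: t-BuCOCl, Et3N, THF, −20 °C; then 1, LiCl, −20 °C → rt
Reagents that add atoms: none
Why: N-acylation of the oxazolidinone by the mixed pivalic anhydride (acyl transfer to the LiCl-activated carbamate nitrogen) is the standard way to load an Evans auxiliary and creates no stereocentre.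

Step 2
Reactants: 4 (4R)-4-benzyl-3-[3-(benzyloxy)propanoyl]-1,3-oxazolidin-2-one; 5 3,4-bis(benzyloxy)benzaldehyde
Product: 8 (4R)-4-benzyl-3-[(2R,3R)-2-[(benzyloxy)methyl]-3-[3,4-bis(benzyloxy)phenyl]-3-hydroxypropanoyl]-1,3-oxazolidin-2-one, via Z-dibutylboron enolate 6 (not isolated), via dibutylboron aldolate 7 (not isolated)
Conditions: n-Bu2BOTf, i-Pr2NEt, CH2Cl2, −78 → 0 °C; then 5, −78 → 0 °C; then pH 7 phosphate buffer, MeOH, 30% H2O2, 0 °C
Reagents that add atoms: none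
Why: Evans syn-aldol reaction: soft enolisation gives the Z-boron enolate, which adds to the aldehyde through a closed Zimmerman–Traxler chair on the enolate face turned away from the auxiliary benzyl group, so the (R)-auxiliary fixes the two new centres as (2R,3R)-syn (the future C4 and C5 of the oxolane), while the covalent, weakly basic boron enolate should not expel the β-benzyloxy group at these temperatures.

Step 3
Reactants: 8 (4R)-4-benzyl-3-[(2R,3R)-2-[(benzyloxy)methyl]-3-[3,4-bis(benzyloxy)phenyl]-3-hydroxypropanoyl]-1,3-oxazolidin-2-one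
Product: 9 (4R)-4-benzyl-3-[(2R,3R)-2-[(benzyloxy)methyl]-3-[3,4-bis(benzyloxy)phenyl]-3-[(tert-butyldimethylsilyl)oxy]propanoyl]-1,3-oxazolidin-2-one
Conditions: TBSOTf, 2,6-lutidine, CH2Cl2, −78 → 0 °C
Reagents that add atoms: tert-butyldimethylsilyl trifluoromethanesulfonate, CC(C)(C)[Si](C)(C)OS(=O)(=O)C(F)(F)F
Why: Silylation with the silyl triflate and a hindered pyridine base protects the benzylic alcohol under non-acidic conditions, so neither retro-aldol cleavage nor ionisation of the electron-rich benzylic centre can occur and both stereocentres stay as set.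

Step 4
Reactants: 9 (4R)-4-benzyl-3-[(2R,3R)-2-[(benzyloxy)methyl]-3-[3,4-bis(benzyloxy)phenyl]-3-[(tert-butyldimethylsilyl)oxy]propanoyl]-1,3-oxazolidin-2-one
Product: 10 (2R,3R)-2-[(benzyloxy)methyl]-3-[3,4-bis(benzyloxy)phenyl]-3-[(tert-butyldimethylsilyl)oxy]propan-1-ol
Conditions: LiBH4, H2O (1 equiv), Et2O, 0 °C → rt
Reagents that add atoms: none
Why: Reductive cleavage of the Evans auxiliary: borohydride attacks the activated exocyclic imide carbonyl and delivers the primary alcohol together with the recoverable oxazolidinone without touching the adjacent stereocentre.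

Step 5
Reactants: 10 (2R,3R)-2-[(benzyloxy)methyl]-3-[3,4-bis(benzyloxy)phenyl]-3-[(tert-butyldimethylsilyl)oxy]propan-1-ol
Product: 11 (2R,3R)-2-[(benzyloxy)methyl]-3-[3,4-bis(benzyloxy)phenyl]-3-[(tert-butyldimethylsilyl)oxy]propanal
Conditions: Dess–Martin periodinane, NaHCO3, CH2Cl2, 0 °C → rt
Reagents that add atoms: none
Why: Dess–Martin oxidation under bicarbonate buffering gives the α-branched aldehyde under essentially neutral conditions, which avoids enolisation (epimerisation or β-elimination of the two β-oxygen groups).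

Step 6
Reactants: 11 (2R,3R)-2-[(benzyloxy)methyl]-3-[3,4-bis(benzyloxy)phenyl]-3-[(tert-butyldimethylsilyl)oxy]propanal
Product: 12 (3RS,4S,5R)-4-[(benzyloxy)methyl]-5-[3,4-bis(benzyloxy)phenyl]-5-[(tert-butyldimethylsilyl)oxy]pent-1-en-3-ol
Conditions: CH2=CHMgBr, THF, −78 °C
Reagents that add atoms: vinylmagnesium bromide, C=C[Mg]Br
Why: Grignard 1,2-addition at low temperature is much faster than enolisation of the aldehyde, and the new carbinol centre may form as a mixture because it becomes a planar enolate carbon in step 11.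

Step 7
Reactants: 12 (3RS,4S,5R)-4-[(benzyloxy)methyl]-5-[3,4-bis(benzyloxy)phenyl]-5-[(tert-butyldimethylsilyl)oxy]pent-1-en-3-ol
Product: 13 tert-butyl{[(1R,2S,3RS)-3-[(benzyloxy)methoxy]-2-[(benzyloxy)methyl]-1-[3,4-bis(benzyloxy)phenyl]pent-4-en-1-yl]oxy}dimethylsilane
Conditions: BnOCH2Cl, i-Pr2NEt, Bu4NI (cat.), CH2Cl2, 40 °C
Reagents that add atoms: benzyl chloromethyl ether, ClCOCc1ccccc1
Why: Alkoxymethylation of the alcohol with the reactive α-chloro ether and an amine base (acetal-type O-alkylation) installs a hydrogenolysable benzyloxymethyl ether without ever forming an alkoxide, so the neighbouring silyl ether cannot migrate.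

Step 8
Reactants: 13 tert-butyl{[(1R,2S,3RS)-3-[(benzyloxy)methoxy]-2-[(benzyloxy)methyl]-1-[3,4-bis(benzyloxy)phenyl]pent-4-en-1-yl]oxy}dimethylsilane
Product: 14 (2RS,3S,4R)-2-[(benzyloxy)methoxy]-3-[(benzyloxy)methyl]-4-[3,4-bis(benzyloxy)phenyl]-4-[(tert-butyldimethylsilyl)oxy]butanal
Conditions: OsO4 (2 mol%), NaIO4, 2,6-lutidine, 1,4-dioxane/H2O (3:1), rt
Reagents that add atoms: osmium tetroxide, O=[Os](=O)(=O)=O; sodium periodate, [Na+].[O-]I(=O)(=O)=O
Why: Lemieux–Johnson oxidative cleavage (osmium-catalysed dihydroxylation followed by periodate glycol cleavage, buffered with lutidine) removes the terminal carbon of the vinyl group and leaves the aldehyde carbon that becomes C2 of the oxolane, without the ozone that would attack the electron-rich arene.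

Step 9
Reactants: 14 (2RS,3S,4R)-2-[(benzyloxy)methoxy]-3-[(benzyloxy)methyl]-4-[3,4-bis(benzyloxy)phenyl]-4-[(tert-butyldimethylsilyl)oxy]butanal
Product: 15 (2RS,3S,4R)-2-[(benzyloxy)methoxy]-3-[(benzyloxy)methyl]-4-[3,4-bis(benzyloxy)phenyl]-4-[(tert-butyldimethylsilyl)oxy]butanoic acid
Conditions: NaClO2, NaH2PO4, 2-methyl-2-butene, t-BuOH/H2O, 0 °C → rt
Reagents that add atoms: sodium chlorite, [Na+].[O-]Cl=O
Why: Pinnick oxidation turns the aldehyde into the carboxylic acid under mildly acidic buffered conditions, the alkene scavenger trapping HOCl before it can chlorinate the arene.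

Step 10
Reactants: 15 (2RS,3S,4R)-2-[(benzyloxy)methoxy]-3-[(benzyloxy)methyl]-4-[3,4-bis(benzyloxy)phenyl]-4-[(tert-butyldimethylsilyl)oxy]butanoic acid
Product: 17 (3RS,4R,5R)-3-[(benzyloxy)methoxy]-4-[(benzyloxy)methyl]-5-[3,4-bis(benzyloxy)phenyl]oxolan-2-one, via hydroxy acid 16 (not isolated)
Conditions: Bu4NF, THF, 0 °C → rt; then AcOH, toluene, 40 °C
Reagents that add atoms: none
Why: Fluoride-mediated desilylation frees the benzylic alcohol and the resulting γ-hydroxy acid lactonises to the five-membered ring on mild acidification, the benzylic C–O bond staying intact so that aryl and benzyloxymethyl groups end up cis on the lactone.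

Step 11
Reactants: 17 (3RS,4R,5R)-3-[(benzyloxy)methoxy]-4-[(benzyloxy)methyl]-5-[3,4-bis(benzyloxy)phenyl]oxolan-2-one; 18 4-(bromomethyl)-1,2-dimethoxybenzene (3,4-dimethoxybenzyl bromide)
Product: 20 (3R,4R,5R)-3-[(benzyloxy)methoxy]-4-[(benzyloxy)methyl]-5-[3,4-bis(benzyloxy)phenyl]-3-[(3,4-dimethoxyphenyl)methyl]oxolan-2-one, via lithium lactone enolate 19 (not isolated)
Conditions: LiN(i-Pr)2, THF, −78 °C; then 18, DMPU, −78 → −40 °C
Reagents that add atoms: none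
Why: Lactone enolate alkylation: deprotonation erases the mixed α-centre, and the benzylic bromide attacks the planar α-alkoxy enolate from the face opposite the two cis substituents at C4 and C5, which places the new benzyl group trans and the oxygen cis to them and sets the quaternary centre as (3R).

Step 12
Reactants: 20 (3R,4R,5R)-3-[(benzyloxy)methoxy]-4-[(benzyloxy)methyl]-5-[3,4-bis(benzyloxy)phenyl]-3-[(3,4-dimethoxyphenyl)methyl]oxolan-2-one
Product: 21 (2R,3R,4R)-2-[(benzyloxy)methoxy]-3-[(benzyloxy)methyl]-4-[3,4-bis(benzyloxy)phenyl]-2-[(3,4-dimethoxyphenyl)methyl]butane-1,4-diol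
Conditions: LiAlH4, THF, 0 °C → rt
Reagents that add atoms: none
Why: Hydride reduction of the lactone with LiAlH4 gives the 1,4-diol and leaves the ethers, the acetal and all three stereocentres untouched.

Step 13
Reactants: 21 (2R,3R,4R)-2-[(benzyloxy)methoxy]-3-[(benzyloxy)methyl]-4-[3,4-bis(benzyloxy)phenyl]-2-[(3,4-dimethoxyphenyl)methyl]butane-1,4-diol
Product: 23 (2R,3R,4R)-4-[(benzyloxy)methoxy]-3-[(benzyloxy)methyl]-2-[3,4-bis(benzyloxy)phenyl]-4-[(3,4-dimethoxyphenyl)methyl]oxolane, via primary tosylate 22 (not isolated)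
Conditions: TsCl, Et3N, 4-(dimethylamino)pyridine (cat.), CH2Cl2, 0 °C → rt; then NaH, THF, 0 → 50 °C
Reagents that add atoms: none
Why: Selective sulfonylation of the primary alcohol and intramolecular Williamson etherification (5-exo-tet attack of the benzylic alkoxide on the primary carbon) close the oxolane ring without breaking the benzylic C–O bond, so its configuration is retained, and the protected tertiary oxygen cannot compete by epoxide formation.

Step 14
Reactants: 23 (2R,3R,4R)-4-[(benzyloxy)methoxy]-3-[(benzyloxy)methyl]-2-[3,4-bis(benzyloxy)phenyl]-4-[(3,4-dimethoxyphenyl)methyl]oxolane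
Product: 24 4-[(2R,3R,4R)-4-[(3,4-dimethoxyphenyl)methyl]-4-hydroxy-3-(hydroxymethyl)oxolan-2-yl]benzene-1,2-diol (target, CNP0115253.1)
Conditions: H2 (1 atm), 10% Pd/C, EtOAc/MeOH, rt
Reagents that add atoms: none
Why: Catalytic hydrogenolysis over palladium cleaves the three benzyl ethers and the benzyloxymethyl acetal (its hemiformal loses formaldehyde) under neutral, reducing conditions that neither epimerise the para-hydroxybenzylic ether centre nor oxidise the catechol.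

## Compound list

1 | (R)-4-benzyl-1,3-oxazolidin-2-one | O=C1N[C@H](Cc2ccccc2)CO1 | starting material
2 | 3-(benzyloxy)propanoic acid | OC(=O)CCOCc1ccccc1 | starting material
3 | 3-(benzyloxy)propanoic pivalic anhydride | CC(C)(C)C(=O)OC(=O)CCOCc1ccccc1 | intermediate
4 | (4R)-4-benzyl-3-[3-(benzyloxy)propanoyl]-1,3-oxazolidin-2-one | O=C(CCOCc1ccccc1)N1[C@H](Cc2ccccc2)COC1=O | intermediate
5 | 3,4-bis(benzyloxy)benzaldehyde | O=Cc1ccc(OCc2ccccc2)c(OCc2ccccc2)c1 | starting material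
6 | (4R)-4-benzyl-3-[(1Z)-3-(benzyloxy)-1-[(dibutylboranyl)oxy]prop-1-en-1-yl]-1,3-oxazolidin-2-one | CCCCB(CCCC)O/C(=C\COCc1ccccc1)N1[C@H](Cc2ccccc2)COC1=O | intermediate
7 | (4R)-4-benzyl-3-[(2R,3R)-2-[(benzyloxy)methyl]-3-[3,4-bis(benzyloxy)phenyl]-3-[(dibutylboranyl)oxy]propanoyl]-1,3-oxazolidin-2-one | CCCCB(CCCC)O[C@@H](c1ccc(OCc2ccccc2)c(OCc2ccccc2)c1)[C@H](C(=O)N1[C@H](Cc2ccccc2)COC1=O)COCc1ccccc1 | intermediate
8 | (4R)-4-benzyl-3-[(2R,3R)-2-[(benzyloxy)methyl]-3-[3,4-bis(benzyloxy)phenyl]-3-hydroxypropanoyl]-1,3-oxazolidin-2-one | O[C@@H](c1ccc(OCc2ccccc2)c(OCc2ccccc2)c1)[C@H](C(=O)N1[C@H](Cc2ccccc2)COC1=O)COCc1ccccc1 | intermediate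
9 | (4R)-4-benzyl-3-[(2R,3R)-2-[(benzyloxy)methyl]-3-[3,4-bis(benzyloxy)phenyl]-3-[(tert-butyldimethylsilyl)oxy]propanoyl]-1,3-oxazolidin-2-one | CC(C)(C)[Si](C)(C)O[C@@H](c1ccc(OCc2ccccc2)c(OCc2ccccc2)c1)[C@H](C(=O)N1[C@H](Cc2ccccc2)COC1=O)COCc1ccccc1 | intermediate
10 | (2R,3R)-2-[(benzyloxy)methyl]-3-[3,4-bis(benzyloxy)phenyl]-3-[(tert-butyldimethylsilyl)oxy]propan-1-ol | CC(C)(C)[Si](C)(C)O[C@@H](c1ccc(OCc2ccccc2)c(OCc2ccccc2)c1)[C@H](CO)COCc1ccccc1 | intermediate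
11 | (2R,3R)-2-[(benzyloxy)methyl]-3-[3,4-bis(benzyloxy)phenyl]-3-[(tert-butyldimethylsilyl)oxy]propanal | CC(C)(C)[Si](C)(C)O[C@@H](c1ccc(OCc2ccccc2)c(OCc2ccccc2)c1)[C@H](C=O)COCc1ccccc1 | intermediate
12 | (3RS,4S,5R)-4-[(benzyloxy)methyl]-5-[3,4-bis(benzyloxy)phenyl]-5-[(tert-butyldimethylsilyl)oxy]pent-1-en-3-ol | CC(C)(C)[Si](C)(C)O[C@@H](c1ccc(OCc2ccccc2)c(OCc2ccccc2)c1)[C@H](C(O)C=C)COCc1ccccc1 | intermediate
13 | tert-butyl{[(1R,2S,3RS)-3-[(benzyloxy)methoxy]-2-[(benzyloxy)methyl]-1-[3,4-bis(benzyloxy)phenyl]pent-4-en-1-yl]oxy}dimethylsilane | CC(C)(C)[Si](C)(C)O[C@@H](c1ccc(OCc2ccccc2)c(OCc2ccccc2)c1)[C@H](C(OCOCc1ccccc1)C=C)COCc1ccccc1 | intermediate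
14 | (2RS,3S,4R)-2-[(benzyloxy)methoxy]-3-[(benzyloxy)methyl]-4-[3,4-bis(benzyloxy)phenyl]-4-[(tert-butyldimethylsilyl)oxy]butanal | CC(C)(C)[Si](C)(C)O[C@@H](c1ccc(OCc2ccccc2)c(OCc2ccccc2)c1)[C@H](C(OCOCc1ccccc1)C=O)COCc1ccccc1 | intermediate
15 | (2RS,3S,4R)-2-[(benzyloxy)methoxy]-3-[(benzyloxy)methyl]-4-[3,4-bis(benzyloxy)phenyl]-4-[(tert-butyldimethylsilyl)oxy]butanoic acid | CC(C)(C)[Si](C)(C)O[C@@H](c1ccc(OCc2ccccc2)c(OCc2ccccc2)c1)[C@H](C(OCOCc1ccccc1)C(O)=O)COCc1ccccc1 | intermediate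
16 | (2RS,3R,4R)-2-[(benzyloxy)methoxy]-3-[(benzyloxy)methyl]-4-[3,4-bis(benzyloxy)phenyl]-4-hydroxybutanoic acid | O[C@@H](c1ccc(OCc2ccccc2)c(OCc2ccccc2)c1)[C@H](C(OCOCc1ccccc1)C(O)=O)COCc1ccccc1 | intermediate
17 | (3RS,4R,5R)-3-[(benzyloxy)methoxy]-4-[(benzyloxy)methyl]-5-[3,4-bis(benzyloxy)phenyl]oxolan-2-one | O=C1O[C@@H](c2ccc(OCc3ccccc3)c(OCc3ccccc3)c2)[C@H](C1OCOCc1ccccc1)COCc1ccccc1 | intermediate
18 | 4-(bromomethyl)-1,2-dimethoxybenzene | COc1ccc(CBr)cc1OC | starting material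
19 | lithium (4R,5R)-3-[(benzyloxy)methoxy]-4-[(benzyloxy)methyl]-5-[3,4-bis(benzyloxy)phenyl]-4,5-dihydrofuran-2-olate | [Li]OC1=C(OCOCc2ccccc2)[C@H](COCc2ccccc2)[C@H](c2ccc(OCc3ccccc3)c(OCc3ccccc3)c2)O1 | intermediate
20 | (3R,4R,5R)-3-[(benzyloxy)methoxy]-4-[(benzyloxy)methyl]-5-[3,4-bis(benzyloxy)phenyl]-3-[(3,4-dimethoxyphenyl)methyl]oxolan-2-one | COc1ccc(C[C@]2(OCOCc3ccccc3)C(=O)O[C@@H](c3ccc(OCc4ccccc4)c(OCc4ccccc4)c3)[C@H]2COCc3ccccc3)cc1OC | intermediate
21 | (2R,3R,4R)-2-[(benzyloxy)methoxy]-3-[(benzyloxy)methyl]-4-[3,4-bis(benzyloxy)phenyl]-2-[(3,4-dimethoxyphenyl)methyl]butane-1,4-diol | COc1ccc(C[C@](OCOCc2ccccc2)(CO)[C@H](COCc2ccccc2)[C@@H](O)c2ccc(OCc3ccccc3)c(OCc3ccccc3)c2)cc1OC | intermediate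
22 | (2R,3R,4R)-2-[(benzyloxy)methoxy]-3-[(benzyloxy)methyl]-4-[3,4-bis(benzyloxy)phenyl]-2-[(3,4-dimethoxyphenyl)methyl]-4-hydroxybutyl 4-methylbenzenesulfonate | COc1ccc(C[C@](OCOCc2ccccc2)(COS(=O)(=O)c2ccc(C)cc2)[C@H](COCc2ccccc2)[C@@H](O)c2ccc(OCc3ccccc3)c(OCc3ccccc3)c2)cc1OC | intermediate
23 | (2R,3R,4R)-4-[(benzyloxy)methoxy]-3-[(benzyloxy)methyl]-2-[3,4-bis(benzyloxy)phenyl]-4-[(3,4-dimethoxyphenyl)methyl]oxolane | COc1ccc(C[C@]2(OCOCc3ccccc3)CO[C@@H](c3ccc(OCc4ccccc4)c(OCc4ccccc4)c3)[C@H]2COCc3ccccc3)cc1OC | intermediate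
24 | 4-[(2R,3R,4R)-4-[(3,4-dimethoxyphenyl)methyl]-4-hydroxy-3-(hydroxymethyl)oxolan-2-yl]benzene-1,2-diol | COc1ccc(C[C@]2(O)CO[C@@H](c3ccc(O)c(O)c3)[C@H]2CO)cc1OC | target

## Step count and risk

Total step count: 14. Longest linear sequence: 14 steps (from 1 and 2 to 24).

The three steps most likely to fail:

Step 2 (Evans aldol). The enolate carries a β-benzyloxy group, so loss of benzyl alcohol to the N-acryloyl imide can compete, and the electron-rich aldehyde adds slowly. The fallback takes the alkoxy group out of the enolate and carries the future CH2OH carbon as a vinyl group. It sets out from 1: N-acylation with (E)-but-2-enoyl chloride (n-BuLi, THF, −78 °C) gives (4R)-4-benzyl-3-[(2E)-but-2-enoyl]-1,3-oxazolidin-2-one F1. Its dienol borinate (n-Bu2BOTf, Et3N, CH2Cl2) adds to 5 at the α-carbon in a deconjugative Evans syn-aldol reaction to give (4R)-4-benzyl-3-[(2R)-2-[(R)-[3,4-bis(benzyloxy)phenyl](hydroxy)methyl]but-3-enoyl]-1,3-oxazolidin-2-one F2, with the same facial sense as in 8. LiBH4 reduction gives (1R,2S)-1-[3,4-bis(benzyloxy)phenyl]-2-ethenylpropane-1,3-diol F3, and double silylation (TBSOTf, 2,6-lutidine) gives (1R,2S)-1-[3,4-bis(benzyloxy)phenyl]-1,3-bis[(tert-butyldimethylsilyl)oxy]-2-ethenylpropane F4. Cleavage of the vinyl group (OsO4 cat., NaIO4, 2,6-lutidine) gives (2S,3R)-3-[3,4-bis(benzyloxy)phenyl]-3-[(tert-butyldimethylsilyl)oxy]-2-{[(tert-butyldimethylsilyl)oxy]methyl}propanal F5, which NaBH4 (MeOH, 0 °C) reduces at once to (2S,3R)-3-[3,4-bis(benzyloxy)phenyl]-3-[(tert-butyldimethylsilyl)oxy]-2-{[(tert-butyldimethylsilyl)oxy]methyl}propan-1-ol F6. Neutral benzylation (2-benzyloxy-1-methylpyridinium trifluoromethanesulfonate, MgO, PhCF3, 83 °C; no alkoxide, so no silyl migration between the two CH2O arms) gives tert-butyl{[(1R,2S)-3-(benzyloxy)-1-[3,4-bis(benzyloxy)phenyl]-2-{[(tert-butyldimethylsilyl)oxy]methyl}propyl]oxy}dimethylsilane F7. Selective cleavage of the primary silyl ether (HF·pyridine, pyridine, THF, 0 °C) comes back to the route at 10.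

Step 11 (quaternary centre by enolate alkylation). The α-alkoxy enolate is hindered, and sluggish alkylation or decomposition of the enolate on warming is possible. The fallback replaces the SN2 alkylation by an aldol addition followed by radical deoxygenation. It sets out from 17: the same lithium enolate (LiN(i-Pr)2, THF, −78 °C) adds to 3,4-dimethoxybenzaldehyde, again anti to the two cis substituents, to give (3S,4R,5R)-3-[(benzyloxy)methoxy]-4-[(benzyloxy)methyl]-5-[3,4-bis(benzyloxy)phenyl]-3-[(RS)-(3,4-dimethoxyphenyl)(hydroxy)methyl]oxolan-2-one F8. 1,1'-Thiocarbonyldiimidazole (4-(dimethylamino)pyridine cat., ClCH2CH2Cl, 60 °C) converts the benzylic alcohol into O-[(3,4-dimethoxyphenyl){(3S,4R,5R)-3-[(benzyloxy)methoxy]-4-[(benzyloxy)methyl]-5-[3,4-bis(benzyloxy)phenyl]-2-oxooxolan-3-yl}methyl] 1H-imidazole-1-carbothioate F9. Barton–McCombie deoxygenation (Bu3SnH, azobisisobutyronitrile, toluene, 90 °C) comes back to the route at 20.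

Step 13 (ring closure). The primary carbon is neopentyl-like and flanked by an oxygenated quaternary centre, so tosylation or displacement may be slow, and sulfonylation of the benzylic alcohol would scramble that centre. The fallback avoids the diol and the displacement altogether by reducing the lactone carbonyl in place. It sets out from 20: i-Bu2AlH (CH2Cl2, −78 °C) gives the lactol (2RS,3R,4R,5R)-3-[(benzyloxy)methoxy]-4-[(benzyloxy)methyl]-5-[3,4-bis(benzyloxy)phenyl]-3-[(3,4-dimethoxyphenyl)methyl]oxolan-2-ol F10. Ionic reduction of its oxocarbenium ion (Et3SiH, BF3·OEt2, CH2Cl2, −78 °C) should be faster than ionisation of the formaldehyde acetal or the benzylic ring C–O bond at that temperature. It comes back to the route at 23.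

## Further compounds

F1 | step 2 | (4R)-4-benzyl-3-[(2E)-but-2-enoyl]-1,3-oxazolidin-2-one | C/C=C/C(=O)N1[C@H](Cc2ccccc2)COC1=O
F2 | step 2 | (4R)-4-benzyl-3-[(2R)-2-[(R)-[3,4-bis(benzyloxy)phenyl](hydroxy)methyl]but-3-enoyl]-1,3-oxazolidin-2-one | O[C@@H](c1ccc(OCc2ccccc2)c(OCc2ccccc2)c1)[C@H](C(=O)N1[C@H](Cc2ccccc2)COC1=O)C=C
F3 | step 2 | (1R,2S)-1-[3,4-bis(benzyloxy)phenyl]-2-ethenylpropane-1,3-diol | O[C@@H](c1ccc(OCc2ccccc2)c(OCc2ccccc2)c1)[C@H](CO)C=C
F4 | step 2 | (1R,2S)-1-[3,4-bis(benzyloxy)phenyl]-1,3-bis[(tert-butyldimethylsilyl)oxy]-2-ethenylpropane | CC(C)(C)[Si](C)(C)O[C@@H](c1ccc(OCc2ccccc2)c(OCc2ccccc2)c1)[C@H](CO[Si](C)(C)C(C)(C)C)C=C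
F5 | step 2 | (2S,3R)-3-[3,4-bis(benzyloxy)phenyl]-3-[(tert-butyldimethylsilyl)oxy]-2-{[(tert-butyldimethylsilyl)oxy]methyl}propanal | CC(C)(C)[Si](C)(C)O[C@@H](c1ccc(OCc2ccccc2)c(OCc2ccccc2)c1)[C@H](CO[Si](C)(C)C(C)(C)C)C=O
F6 | step 2 | (2S,3R)-3-[3,4-bis(benzyloxy)phenyl]-3-[(tert-butyldimethylsilyl)oxy]-2-{[(tert-butyldimethylsilyl)oxy]methyl}propan-1-ol | CC(C)(C)[Si](C)(C)O[C@@H](c1ccc(OCc2ccccc2)c(OCc2ccccc2)c1)[C@H](CO[Si](C)(C)C(C)(C)C)CO
F7 | step 2 | tert-butyl{[(1R,2S)-3-(benzyloxy)-1-[3,4-bis(benzyloxy)phenyl]-2-{[(tert-butyldimethylsilyl)oxy]methyl}propyl]oxy}dimethylsilane | CC(C)(C)[Si](C)(C)O[C@@H](c1ccc(OCc2ccccc2)c(OCc2ccccc2)c1)[C@H](CO[Si](C)(C)C(C)(C)C)COCc1ccccc1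
F8 | step 11 | (3S,4R,5R)-3-[(benzyloxy)methoxy]-4-[(benzyloxy)methyl]-5-[3,4-bis(benzyloxy)phenyl]-3-[(RS)-(3,4-dimethoxyphenyl)(hydroxy)methyl]oxolan-2-one | COc1ccc(C(O)[C@]2(OCOCc3ccccc3)C(=O)O[C@@H](c3ccc(OCc4ccccc4)c(OCc4ccccc4)c3)[C@H]2COCc3ccccc3)cc1OC
F9 | step 11 | O-[(3,4-dimethoxyphenyl){(3S,4R,5R)-3-[(benzyloxy)methoxy]-4-[(benzyloxy)methyl]-5-[3,4-bis(benzyloxy)phenyl]-2-oxooxolan-3-yl}methyl] 1H-imidazole-1-carbothioate | COc1ccc(C(OC(=S)n3ccnc3)[C@]2(OCOCc3ccccc3)C(=O)O[C@@H](c3ccc(OCc4ccccc4)c(OCc4ccccc4)c3)[C@H]2COCc3ccccc3)cc1OC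
F10 | step 13 | (2RS,3R,4R,5R)-3-[(benzyloxy)methoxy]-4-[(benzyloxy)methyl]-5-[3,4-bis(benzyloxy)phenyl]-3-[(3,4-dimethoxyphenyl)methyl]oxolan-2-ol | COc1ccc(C[C@]2(OCOCc3ccccc3)C(O)O[C@@H](c3ccc(OCc4ccccc4)c(OCc4ccccc4)c3)[C@H]2COCc3ccccc3)cc1OC
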